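Divide the rate of making product by the catalyst charged: this ratio, the turnover rate, counts the cycles each catalyst makes per minute, the inverse of one cycle's time constant.

| flask | starting material | reagent | free catalyst | remark |
|---|---|---|---|---|
| spring | 1 M | 0.60 equiv | 5 mol% | run made earlier |
| autumn | 1.6 M | 0.60 equiv | 5 mol% | run made earlier |
| summer | 0.73 M | 0.60 equiv | 10 mol% | run made earlier |
| flask | 0.73 M | 0.600 equiv | 5 mol% |  |

| run | time / min | product / % | starting material / % |
|---|---|---|---|
| spring | 0.417 | 8.4 | 80.7 |
| spring | 0.667 | 14.3 | 72.0 |
| spring | 0.833 | 17.4 | 66.3 |
| spring | 1.33 | 27.1 | 52.3 |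
| spring | 2.00 | 37.6 | 39.3 |
| spring | 3.00 | 43.9 | 32.5 |
| spring | 5.00 | 43.6 | 31.7 |
| autumn | 0.250 | 5.2 | 84.9 |
| autumn | 0.667 | 16.2 | 67.7 |
| autumn | 1.33 | 30.7 | 45.3 |
| autumn | 2.00 | 38.7 | 34.4 |
| autumn | 3.00 | 40.5 | 31.3 |
| autumn | 4.00 | 41.2 | 32.2 |
| autumn | 5.00 | 40.8 | 31.8 |
| summer | 0.417 | 14.8 | 67.8 |
| summer | 1.33 | 43.1 | 32.8 |
| summer | 2.00 | 50.7 | 24.0 |
| summer | 3.00 | 51.5 | 23.3 |
| summer | 5.00 | 51.6 | 22.8 |

(each reading ± 0.3 percentage points)

- the numbers in the tables scatter by 0.3 percentage points (one standard deviation)
- a reading of starting material is of its free form alone

1. factor on the rate of making product when 30 % of the starting material are converted if reagent is charged twice over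
2. factor on the rate when 30 % of the starting material are converted if free catalyst is charged at 0.5 mol% instead

Watch the spring run in slow motion. In the first instants, at 0.417 min, starting material already reads 80.7 % while product reads 8.4 %, so the missing part is more than the catalyst charged, and something besides the catalyst holds starting material.

In the middle, product climbs almost on a straight line. Take its slope from 0.417 min to 1.33 min, a stretch that brackets 30 % conversion, and divide by the loading: the turnover rate reads 4.10 /min.

At the end, product stands at 43.9 % at 3.00 min and 43.6 % at 5.00 min, with starting material still reading 31.7 %, so expect reagent to be the limiting reagent.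

Now multiply this reading by the catalyst in the flask. My own reckoning gives 0.150 M/min at 30 % conversion, and with the turnover held fixed, the lower loading gives a factor of 0.100. The forecast is close to that factor but not equal to it: 0.093, with 1.2 for doubled reagent. Its ground: “so rate scales roughly first order with catalyst”.

The flask gives 1.10 and 0.0272, with a rate of 0.142 M/min at 0.843 min.

    starting material + free catalyst → catalyst intermediate A (k = 0.620 /M/s)
    catalyst intermediate A → catalyst intermediate B (k = 12.0 /s)
    reagent + catalyst intermediate B → catalyst intermediate C (k = 1.60 /M/s)
    catalyst intermediate C → released group + catalyst intermediate D (k = 0.130 /s)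
    catalyst intermediate D ⇌ free catalyst + product (K = 8.60 M, k = 0.610 /s)
    2 reagent → homo dimer (k = 0.00840 /M/s)
    starting material + released group ⇌ idle adduct, settled at all times (K = 2.50 /M)

The binding of starting material and released group into idle adduct is one part of this flask's weak answer to reagent: without it, the apparent order in reagent at that conversion goes from 0.23 to 0.43. The flask's turnover, 0.142 M/min over its catalyst, is 3.90 /min, close to the 4.10 /min read from spring. Each cycle passes through the step from catalyst intermediate C to released group, at 7.80 /min, so turnover over this constant reads the share of catalyst held as intermediate C: 50.0 % in the flask. At 0.5 mol%, the factor 0.0272 gives a turnover of 1.06 /min, lower than 4.10 /min. That reads as a share of 13.6 %, and the share of catalyst intermediate C at the same conversion with that loading is 13.5 %.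

The readings were generated by integration for an exercise; scatter was added.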